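**Plan**

1. Retrosynthesis (eremophilane numbering): the two esters are taken off to the 8α,9α-diol; the C7–C11 and C8–O bonds go back to a 7α,8α-epoxide opened by an isopropenyl nucleophile; the C2 ketone is moved back to C1; ring B is then cut at C5–C6 and C9–C10.
2. The two cuts give (S)-3,4-dimethylcyclohex-2-enone (ring A, C5=C10 as dienophile) and an (E)-1-silyloxybutadiene (C6–C7–C8–C9); the enone comes from propanal and methyl vinyl ketone.
3. Forward: ring A (organocatalytic Michael–aldol, methyl addition, dehydrogenation), ring B in one [4+2] cycloaddition, carbonyl shift C1→C2, hydroxyl-directed epoxidation, epoxide opening, acetylation, senecioylation.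
4. Enabling feature: ring B is a cyclohexane fused cis to ring A across C5–C10, with quaternary C5 next to the C4 methyl stereocentre, oxygen-bearing C9 next to C10, and a trans C/O pair on C7/C8 (an opened 7,8-epoxide). C6–C9 therefore map onto a 1-oxydiene and C5=C10 onto a ring A enone whose C1 carbonyl is a helper, later moved to C2.
5. Stereochemistry: C4 by amine catalysis; C5, C10 and C9 together in the cycloaddition (anti to the C4 methyl, suprafacial, endo); C8 by epoxidation directed by the 9α-hydroxyl; C7 by SN2 inversion.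

Key step: step 5

Remark: atoms are numbered as in eremophilane (ring A = C1–C5, C10; ring B = C5–C10; C14 on C5, C15 on C4, C11–C13 = isopropenyl on C7). α/β refer to the usual drawing with both ring methyls β; the target is then 7β-isopropenyl, 8α-OAc, 9α-O-senecioyl, 10β-H, i.e. (4S,5R,7R,8R,9S,10S). Compounds 9 to 16 lack C11–C13 and are named as 11,12,13-trinoreremophilanes.

**Route**

Step 1
Reactants: 1 propanal; 2 methyl vinyl ketone (but-3-en-2-one)
Product: 4 (S)-4-methylcyclohex-2-en-1-one, via (S)-2-methyl-5-oxohexanal 3 (not isolated)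
Conditions: (R)-2-(methoxydiphenylmethyl)pyrrolidine (5 mol %), ethyl 3,4-dihydroxybenzoate (20 mol %), neat, 4 °C; then LiOH (0.1 equiv), iPrOH, rt
Reagents that add atoms: none
Why: Enamine-catalysed asymmetric Michael addition of propanal to the vinyl ketone followed by base-mediated intramolecular aldol condensation (a two-stage Robinson-type annulation) should give the enone; the stereocentre (future C4) is set in the Michael step by attack on the enamine face remote from the diphenylmethoxymethyl group, for which the (R)-catalyst is expected to give the (S)-aldehyde (the enantiomeric catalyst would be taken if the sense proved opposite).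

Step 2
Reactants: 4 (S)-4-methylcyclohex-2-en-1-one
Product: 5 (3R,4S)-3,4-dimethyl-1-(trimethylsilyloxy)cyclohex-1-ene
Conditions: MeMgBr (1.2 equiv), CuBr·SMe2 (5 mol %), TMSCl (2 equiv), THF, −78 °C; Et3N, pentane work-up
Reagents that add atoms: methylmagnesium bromide, C[Mg]Br; chlorotrimethylsilane, C[Si](C)(C)Cl
Why: Copper-catalysed conjugate addition of the Grignard reagent with chlorosilane trapping of the enolate puts the future C14 methyl in place (trans to the existing methyl, a centre erased in step 3) and fixes the silyl enol ether on the side needed for the dehydrogenation.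

Step 3
Reactants: 5 (3R,4S)-3,4-dimethyl-1-(trimethylsilyloxy)cyclohex-1-ene
Product: 6 (S)-3,4-dimethylcyclohex-2-en-1-one
Conditions: Pd(OAc)2 (1.05 equiv), MeCN, rt
Reagents that add atoms: none
Why: Saegusa–Ito oxidation: the silyl enol ether gives a palladium enolate of divalent palladium whose only β-hydrogen (on the methyl-bearing carbon) is eliminated, so the 3-methyl enone should form regiospecifically with the C4 stereocentre untouched.

Step 4
Reactants: 7 (E)-but-2-enal (crotonaldehyde)
Product: 8 (E)-1-(tert-butyldimethylsilyloxy)buta-1,3-diene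
Conditions: TBSOTf (1.1 equiv), Et3N (1.3 equiv), Et2O, 0 °C → rt
Reagents that add atoms: tert-butyldimethylsilyl trifluoromethanesulfonate, CC(C)(C)[Si](C)(C)OS(=O)(=O)C(F)(F)F
Why: Soft enolisation (O-silylation, then γ-deprotonation by the amine) of the enal should give the 1-silyloxydiene mainly as the (E)-isomer; the (Z)-isomer cannot reach the s-cis conformation and should stay out of step 5.

Step 5
Reactants: 6 (S)-3,4-dimethylcyclohex-2-en-1-one; 8 (E)-1-(tert-butyldimethylsilyloxy)buta-1,3-diene
Product: 9 9α-(tert-butyldimethylsilyloxy)-11,12,13-trinor-10βH-eremophil-7-en-1-one (cis-fused; 4β,5β-dimethyl)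
Conditions: Tf2NH (10 mol %), 8 (2 equiv), CH2Cl2, −78 → −40 °C; Et3N quench
Reagents that add atoms: none
Why: Lewis-acid-catalysed normal-demand Diels–Alder reaction: Tf2NH and the diene generate TBSNTf2, which silylates the C1 carbonyl of 6 and lowers the LUMO of C5=C10; the cycloaddition is concerted but strongly asynchronous, the C5–C6 bond (diene terminus remote from oxygen onto the enone β-carbon) running ahead of C9–C10, and silyl transfer releases the catalyst. The closest known reaction type is the silyl triflimide (or mixed aluminium halide) catalysed cycloaddition of silyloxydienes to 3-alkylcyclohex-2-enones, which builds a quaternary centre at the β-carbon. Ring B closes by suprafacial [4+2] addition across C5=C10, so the ring fusion must be cis (10β-H cis to the C5 methyl). C5 and C10 are controlled by the C4 stereocentre: allylic 1,2-strain with the C5 methyl holds the C4 methyl pseudoaxial and the diene adds to the opposite face, which makes the two methyls cis; C9 is controlled by the endo rule, the outside silyloxy group of the (E)-diene ending cis to the C1 carbonyl, i.e. 9α. The step needs ortho regioselectivity (oxygen-polarised diene matched with the enone β-carbon), facial selectivity (pseudoaxial C4 methyl) and endo selectivity (overlap with the silylated carbonyl), and the β-silyloxy ketone must not eliminate, hence the low temperature and the basic quench.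

Step 6
Reactants: 9 9α-(tert-butyldimethylsilyloxy)-11,12,13-trinor-10βH-eremophil-7-en-1-one
Product: 11 9α-(tert-butyldimethylsilyloxy)-11,12,13-trinor-10βH-eremophila-1,7-dien-1-yl trifluoromethanesulfonate, via potassium enolate 10 (not isolated)
Conditions: KN(SiMe3)2 (1.1 equiv), THF, −78 °C; then PhNTf2 (1.2 equiv), −78 → 0 °C
Reagents that add atoms: N-phenylbis(trifluoromethanesulfonimide), FC(F)(F)S(=O)(=O)N(c1ccccc1)S(=O)(=O)C(F)(F)F (KN(SiMe3)2 supplies the potassium of intermediate 10 only)
Why: Kinetic deprotonation should take the unhindered C2 methylene and not the ring-fusion C10–H (which would expel the C9 silyloxy group by E1cB), and O-triflation of the enolate fixes the C1=C2 enol triflate needed for the carbonyl shift without touching a stereocentre.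

Step 7
Reactants: 11 9α-(tert-butyldimethylsilyloxy)-11,12,13-trinor-10βH-eremophila-1,7-dien-1-yl trifluoromethanesulfonate
Product: 13 9α-(tert-butyldimethylsilyloxy)-11,12,13-trinor-10βH-eremophil-7-en-2-one, via morpholine enamine 12 (not isolated)
Conditions: Pd(OAc)2 (10 mol %), P(4-MeOC6H4)3 (20 mol %), norbornene (50 mol %), 4-(benzoyloxy)morpholine (1.5 equiv), iPrOH (3 equiv), Cs2CO3 (2.5 equiv), 1,4-dioxane, 100 °C; then 1 M HCl, THF, 0 °C
Reagents that add atoms: water, O (the ketone oxygen); 4-(benzoyloxy)morpholine, O=C(ON1CCOCC1)c1ccccc1 (supplies the morpholine unit of intermediate 12 only)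
Why: Catellani-type palladium/norbornene relay (1,2-carbonyl transposition through α-amination of an alkenyl triflate): zerovalent palladium inserts into the C1–O bond, norbornene carries the metal to the vinylic C2–H, the N–O reagent aminates C2, norbornene leaves and the C1–Pd bond is reduced by hydride from isopropoxide, so that hydrolysis of the enamine should give the C2 ketone; no stereocentre is formed and C10, now β to the carbonyl, can no longer epimerise.

Step 8
Reactants: 13 9α-(tert-butyldimethylsilyloxy)-11,12,13-trinor-10βH-eremophil-7-en-2-one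
Product: 14 9α-hydroxy-11,12,13-trinor-10βH-eremophil-7-en-2-one
Conditions: Bu4NF (1.2 equiv), THF, 0 °C → rt; aq NH4Cl
Reagents that add atoms: none
Why: Fluoride-induced cleavage of the silyl ether frees the allylic 9α-hydroxyl that must direct the epoxidation; the ketone and the alkene are inert.

Step 9
Reactants: 14 9α-hydroxy-11,12,13-trinor-10βH-eremophil-7-en-2-one
Product: 15 7α,8α-epoxy-9α-hydroxy-11,12,13-trinor-10βH-eremophilan-2-one
Conditions: VO(acac)2 (5 mol %), tBuOOH (1.5 equiv), CH2Cl2, 0 °C → rt
Reagents that add atoms: tert-butyl hydroperoxide, CC(C)(C)OO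
Why: Hydroxyl-directed epoxidation: the vanadium alkoxide of the allylic alcohol delivers the peroxide oxygen to the face of C7=C8 syn to the 9α-hydroxyl, which sets the C8–O bond α (and C7 for inversion in step 10); the saturated ketone does not react with this reagent.

Step 10
Reactants: 15 7α,8α-epoxy-9α-hydroxy-11,12,13-trinor-10βH-eremophilan-2-one
Product: 17 8α,9α-dihydroxy-10βH-eremophil-11-en-2-one, via dilithium enolate alkoxide 16 (not isolated)
Conditions: LiN(iPr)2 (2.2 equiv), THF, −78 °C; then CH2=C(CH3)MgBr (4 equiv), CuI (20 mol %), −30 → 0 °C; aq NH4Cl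
Reagents that add atoms: isopropenylmagnesium bromide, C=C(C)[Mg]Br (LiN(iPr)2 supplies the lithium of intermediate 16 only)
Why: The ketone is first masked as its lithium enolate (and the hydroxyl as alkoxide); copper-catalysed Grignard opening of the epoxide by SN2 attack at C7, the carbon remote from the electron-withdrawing C9 oxygen, with inversion (trans-diaxial opening, as for cis-3-alkoxycyclohexene oxides) should then place the isopropenyl group β and trans to the 8α-hydroxyl, and aqueous work-up returns the ketone.

Step 11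
Reactants: 17 8α,9α-dihydroxy-10βH-eremophil-11-en-2-one
Product: 18 8α-acetoxy-9α-hydroxy-10βH-eremophil-11-en-2-one
Conditions: Ac2O (1.1 equiv), pyridine, CH2Cl2, 0 °C
Reagents that add atoms: acetic anhydride, CC(=O)OC(C)=O
Why: Kinetically selective acylation of a cis-diol: the equatorial 8α-hydroxyl should react much faster than the axial 9α-hydroxyl, which is flanked by the ring fusion and is syn-axial to C4; no stereocentre is affected.

Step 12
Reactants: 18 8α-acetoxy-9α-hydroxy-10βH-eremophil-11-en-2-one
Product: 19 8α-acetoxy-9α-(3-methylbut-2-enoyloxy)-10βH-eremophil-11-en-2-one (target)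
Conditions: 3-methylbut-2-enoyl chloride (3 equiv), DMAP (20 mol %), pyridine, CH2Cl2, 0 → 40 °C
Reagents that add atoms: 3-methylbut-2-enoyl chloride, CC(C)=CC(=O)Cl
Why: DMAP-catalysed acylation through the acylpyridinium ion should esterify the remaining hindered axial alcohol; pyridine rather than a trialkylamine is used to avoid vinylketene formation and deconjugation of the senecioyl group, and the equatorial acetate has no driving force to migrate.

**Compound list**

1 | propanal | CCC=O | starting material
2 | methyl vinyl ketone | CC(=O)C=C | starting material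
3 | (S)-2-methyl-5-oxohexanal | CC(=O)CC[C@H](C)C=O | intermediate
4 | (S)-4-methylcyclohex-2-en-1-one | O=C1CC[C@H](C)C=C1 | intermediate
5 | (3R,4S)-3,4-dimethyl-1-(trimethylsilyloxy)cyclohex-1-ene | C[Si](C)(C)OC1=C[C@H](C)[C@@H](C)CC1 | intermediate
6 | (S)-3,4-dimethylcyclohex-2-en-1-one | O=C1CC[C@H](C)C(C)=C1 | intermediate
7 | (E)-but-2-enal | C/C=C/C=O | starting material
8 | (E)-1-(tert-butyldimethylsilyloxy)buta-1,3-diene | C=C/C=C/O[Si](C)(C)C(C)(C)C | intermediate
9 | 9α-(tert-butyldimethylsilyloxy)-11,12,13-trinor-10βH-eremophil-7-en-1-one | C1=CC[C@@]2(C)[C@H](C(=O)CC[C@@H]2C)[C@@H]1O[Si](C)(C)C(C)(C)C | intermediate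
10 | potassium C1(2)-enolate of 9 | [K+].C1=CC[C@@]2(C)[C@H](C([O-])=CC[C@@H]2C)[C@@H]1O[Si](C)(C)C(C)(C)C | intermediate
11 | 9α-(tert-butyldimethylsilyloxy)-11,12,13-trinor-10βH-eremophila-1,7-dien-1-yl trifluoromethanesulfonate | C1=CC[C@@]2(C)[C@H](C(OS(=O)(=O)C(F)(F)F)=CC[C@@H]2C)[C@@H]1O[Si](C)(C)C(C)(C)C | intermediate
12 | 4-[9α-(tert-butyldimethylsilyloxy)-11,12,13-trinor-10βH-eremophila-1,7-dien-2-yl]morpholine | C1=CC[C@@]2(C)[C@H](C=C(N3CCOCC3)C[C@@H]2C)[C@@H]1O[Si](C)(C)C(C)(C)C | intermediate
13 | 9α-(tert-butyldimethylsilyloxy)-11,12,13-trinor-10βH-eremophil-7-en-2-one | C1=CC[C@@]2(C)[C@H](CC(=O)C[C@@H]2C)[C@@H]1O[Si](C)(C)C(C)(C)C | intermediate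
14 | 9α-hydroxy-11,12,13-trinor-10βH-eremophil-7-en-2-one | C1=CC[C@@]2(C)[C@H](CC(=O)C[C@@H]2C)[C@@H]1O | intermediate
15 | 7α,8α-epoxy-9α-hydroxy-11,12,13-trinor-10βH-eremophilan-2-one | [C@@H]12C[C@@]3(C)[C@H](CC(=O)C[C@@H]3C)[C@H](O)[C@@H]1O2 | intermediate
16 | dilithium salt of 15 (9-alkoxide; drawn as the C2(3)-enolate, the C1(2)-enolate serves equally) | [Li+].[Li+].[C@@H]12C[C@@]3(C)[C@H](CC([O-])=C[C@@H]3C)[C@H]([O-])[C@@H]1O2 | intermediate
17 | 8α,9α-dihydroxy-10βH-eremophil-11-en-2-one | C=C(C)[C@H]1C[C@@]2(C)[C@H](CC(=O)C[C@@H]2C)[C@H](O)[C@@H]1O | intermediate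
18 | 8α-acetoxy-9α-hydroxy-10βH-eremophil-11-en-2-one | C=C(C)[C@H]1C[C@@]2(C)[C@H](CC(=O)C[C@@H]2C)[C@H](O)[C@@H]1OC(C)=O | intermediate
19 | (4S,5R,7R,8R,9S,10S)-8α-acetoxy-9α-(3-methylbut-2-enoyloxy)-10βH-eremophil-11-en-2-one | C=C(C)[C@H]1C[C@@]2(C)[C@H](CC(=O)C[C@@H]2C)[C@H](OC(=O)C=C(C)C)[C@@H]1OC(C)=O | target

**Count**

Total: 12 steps. Longest linear sequence: 11 steps (steps 1–3 and 5–12); step 4 is a one-step side branch.

**The three steps most likely to fail**

Step 5. The silyl Lewis acid may divert the reaction from the concerted path into a stepwise Michael addition that ends in open-chain product. The β-silyloxy ketone may also lose silanol, or endo and facial selectivity may erode at the temperature needed to reach the hindered β-carbon. The fallback sets out from 6 and comes back at 9. It drops acid catalysis for a pressure-driven, purely thermal cycloaddition and replaces the silyl dienol ether by the acid-stable enol acetate. Enone 6 and commercial (E)-1-acetoxybuta-1,3-diene at about 12 kbar (CH2Cl2, 40 °C) should give, by the same ortho, endo and anti mode, 9α-acetoxy-11,12,13-trinor-10βH-eremophil-7-en-1-one F1. Mild transesterification (K2CO3 (0.2 equiv), MeOH, 0 °C, or a lipase in MeOH) should give 9α-hydroxy-11,12,13-trinor-10βH-eremophil-7-en-1-one F2. TBSOTf and 2,6-lutidine (CH2Cl2, −78 °C) then return to 9.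

Step 7. The alkenylpalladium species may be reduced before the amination occurs (plain loss of the triflate), or the relay may stall at the C1 position, which is flanked by the ring fusion. The fallback sets out from 9 and comes back at 13; it is the classical sulfide-based 1,2-carbonyl transposition. Kinetic enolate formation and sulfenylation (LiN(iPr)2, then PhSSPh, THF, −78 °C) should give 9α-(tert-butyldimethylsilyloxy)-2-(phenylthio)-11,12,13-trinor-10βH-eremophil-7-en-1-one F3. Reduction (NaBH4, MeOH, 0 °C) should give the 1-hydroxy-2-(phenylthio) compound F4. Mesylation (MsCl, Et3N, CH2Cl2, 0 °C) should give the 1-methanesulfonate F5. Elimination towards the sulfur-acidified C2–H (KOtBu, THF, 0 °C) should give the vinyl sulfide 9α-(tert-butyldimethylsilyloxy)-2-(phenylthio)-11,12,13-trinor-10βH-eremophila-1,7-diene F6. Hydrolysis (HgCl2, CaCO3, MeCN/H2O, 50 °C) returns to 13.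

Step 10. The organometallic may attack C8 instead of C7 if the conformational bias of the cis-decalin outweighs the inductive bias. The ketone may be masked incompletely and add the Grignard reagent, or bromide may open the epoxide. The fallback sets out from 14 and comes back at 18. It replaces in-flask masking by covalent protection of the ketone and of the C9 oxygen, which also removes the need for a selective acetylation. Ketalisation (ethylene glycol, PPTS, benzene, reflux with water removal) should give 2,2-ethylenedioxy-11,12,13-trinor-10βH-eremophil-7-en-9α-ol F7. Directed epoxidation (VO(acac)2, tBuOOH) should give the 7α,8α-epoxide F8. Silylation (Et3SiCl, imidazole, DMF) should give the 9α-triethylsilyl ether F9, whose bulky, electron-withdrawing C9 substituent reinforces attack at C7. Opening with CH2=C(CH3)MgBr and CuI (10 mol %) in THF at −30 °C should give 2,2-ethylenedioxy-9α-(triethylsilyloxy)-10βH-eremophil-11-en-8α-ol F10. Acetylation (Ac2O, DMAP, pyridine) should give the 8α-acetate F11. Aqueous acetic acid (AcOH/THF/H2O, 40 °C) removes the silyl ether and the dioxolane and returns to 18.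

Further compounds
F1 | step 5 | 9α-acetoxy-11,12,13-trinor-10βH-eremophil-7-en-1-one | C1=CC[C@@]2(C)[C@H](C(=O)CC[C@@H]2C)[C@@H]1OC(C)=O
F2 | step 5 | 9α-hydroxy-11,12,13-trinor-10βH-eremophil-7-en-1-one | C1=CC[C@@]2(C)[C@H](C(=O)CC[C@@H]2C)[C@@H]1O
F3 | step 7 | 9α-(tert-butyldimethylsilyloxy)-2-(phenylthio)-11,12,13-trinor-10βH-eremophil-7-en-1-one (C2 epimers) | C1=CC[C@@]2(C)[C@H](C(=O)C(Sc3ccccc3)C[C@@H]2C)[C@@H]1O[Si](C)(C)C(C)(C)C
F4 | step 7 | 9α-(tert-butyldimethylsilyloxy)-2-(phenylthio)-11,12,13-trinor-10βH-eremophil-7-en-1-ol (C1 and C2 epimers) | C1=CC[C@@]2(C)[C@H](C(O)C(Sc3ccccc3)C[C@@H]2C)[C@@H]1O[Si](C)(C)C(C)(C)C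
F5 | step 7 | 9α-(tert-butyldimethylsilyloxy)-2-(phenylthio)-11,12,13-trinor-10βH-eremophil-7-en-1-yl methanesulfonate | C1=CC[C@@]2(C)[C@H](C(OS(C)(=O)=O)C(Sc3ccccc3)C[C@@H]2C)[C@@H]1O[Si](C)(C)C(C)(C)C
F6 | step 7 | 9α-(tert-butyldimethylsilyloxy)-2-(phenylthio)-11,12,13-trinor-10βH-eremophila-1,7-diene | C1=CC[C@@]2(C)[C@H](C=C(Sc3ccccc3)C[C@@H]2C)[C@@H]1O[Si](C)(C)C(C)(C)C
F7 | step 10 | 2,2-ethylenedioxy-11,12,13-trinor-10βH-eremophil-7-en-9α-ol | C1=CC[C@@]2(C)[C@H](CC3(OCCO3)C[C@@H]2C)[C@@H]1O
F8 | step 10 | 7α,8α-epoxy-2,2-ethylenedioxy-11,12,13-trinor-10βH-eremophilan-9α-ol | [C@@H]12C[C@@]3(C)[C@H](CC4(OCCO4)C[C@@H]3C)[C@H](O)[C@@H]1O2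
F9 | step 10 | 7α,8α-epoxy-2,2-ethylenedioxy-9α-(triethylsilyloxy)-11,12,13-trinor-10βH-eremophilane | [C@@H]12C[C@@]3(C)[C@H](CC4(OCCO4)C[C@@H]3C)[C@H](O[Si](CC)(CC)CC)[C@@H]1O2
F10 | step 10 | 2,2-ethylenedioxy-9α-(triethylsilyloxy)-10βH-eremophil-11-en-8α-ol | C=C(C)[C@H]1C[C@@]2(C)[C@H](CC3(OCCO3)C[C@@H]2C)[C@H](O[Si](CC)(CC)CC)[C@@H]1O
F11 | step 10 | 8α-acetoxy-2,2-ethylenedioxy-9α-(triethylsilyloxy)-10βH-eremophil-11-ene | C=C(C)[C@H]1C[C@@]2(C)[C@H](CC3(OCCO3)C[C@@H]2C)[C@H](O[Si](CC)(CC)CC)[C@@H]1OC(C)=O
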